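The runs were generated by integration with made-up constants, and the scatter is random.

We want to know what holds the largest part of the G at the end of north and of north-east, and how much D north then has, and we reckon from the X-poor end and the X-rich end and join them.

| setting | red | teal | ochre | north | north-east |
|---|---|---|---|---|---|
| G | 0.10 M | 0.10 M | 0.10 M | 0.10 M | 0.10 M |
| X | 0.062 M | 0.13 M | 0.42 M | 0.400 M | 0.0500 M |
| remark | run made earlier | run made earlier | run made earlier |  |  |
| time |  |  |  | 20 min | 20 min |

- red (time / min: D / %): 1.33: 4; 4.00: 2; 6.00: 0; 10.0: 0
- teal (time / min: D / %): 1.33: 0; 4.00: 1; 6.00: 1; 10.0: 1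
- ochre (time / min: D / %): 2.50: 18; 5.00: 24; 8.00: 22; 10.0: 27

(readings scatter by 2 percentage points)

- which of these holds the largest part of the G at the end of north (L / Q / G / D)
- which of these holds the largest part of the G at the end of north-east (L / Q / G / D)
- how much D is there at the end of north, in percent of the G charged



All amounts below are fractions of the G charge.

1. The X-poor end: north-east is charged with 0.500 of X, and each G that reacts takes at least one X, so at least 50.0% of the G stays unreacted. We name G.

2. Red and teal hold 0.620 and 1.30 of X, under the 2 that carry each G to Q, and their D stays at or under 4%, so we read stepwise addition, with D coming last.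

3. The X-rich end: ochre reads D at 24%, 22% and 27% with X to spare, which looks like a reversible last step. We suppose each addition frees one by-product and put every G into Q or D. With D at 24.3%, the end quotient (the equilibrium constant of the last step), D times by-product over Q times X, reads 0.369.

4. Solving the same quotient with the 4.00 of X in north gives D = 22.7%, and Q holds more than D.

5. The weak link is that no reading shows where the rest of the G stands. So we let half of it leave the chain after one addition: the quotient becomes 0.673, yet north still gets D = 23.4%, with Q at 26.6%. We commit to that D.

The forecast says Q for north, G for north-east and D at 25%, a little above ours, with “slightly lower X offset by the longer time”.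

    G + X → L + E (k = 0.370 M⁻¹ s⁻¹)
    X + Q ⇌ D + E (K = 0.530, k = 0.0140 M⁻¹ s⁻¹)
    X + L → Q + E (k = 0.440 M⁻¹ s⁻¹)
    L → J (k = 0.0740 s⁻¹)

North ends with Q largest at 39.8%, then J at 36.4% and D at 23.9%, and north-east with G at 54.3%, so the forecast stands on all three. The neighbouring flask is north with 1.6 M of X, which is 16.0 of the G charge. The end quotient 0.369 gives D = 65.0% there, and that neighbouring flask ends with Q at 23.7% and D at 66.1%.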